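Turn each run into times, fastest first, and ask what is still at work in the oak flask at the time asked.

| flask | starting material | partner | free catalyst | target | time |
|---|---|---|---|---|---|
| elm | 0.0500 M | 0.0500 M | 5.00 × 10⁻⁴ M |  |  |
| larch | 0.0250 M | 0.0250 M | 5.00 × 10⁻⁴ M |  |  |
| birch | 0.0500 M | 0.0500 M | 5.00 × 10⁻⁴ M | 0.0250 M |  |
| oak | 0.0500 M | 0.0250 M | 0.00150 M |  | 26 min |

- elm run (time / min: [starting material] / M): 1.0: 0.0420; 1.8: 0.0375; 3.0: 0.0335; 5.2: 0.0272; 8.9: 0.0199; 15: 0.0139; 26: 0.0071
- larch run (time / min: [starting material] / M): 1.0: 0.0223; 1.8: 0.0207; 3.0: 0.0174; 5.2: 0.0153; 8.9: 0.0116; 15: 0.0071; 26: 0.0030
- birch run (time / min: [starting material] / M): 1.0: 0.0421; 1.8: 0.0377; 3.0: 0.0329; 5.2: 0.0267; 8.9: 0.0201; 15: 0.0132; 26: 0.0075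

(each reading ± 3 × 10⁻⁴ M)

- Overall: starting material + partner -> target, with free catalyst as catalyst.
- Constant volume, constant temperature.

- starting material in the oak run at 26 min, as a share of the starting material charged

The lowest rung is the opening. In the elm run the first-minute fall of c(starting material) is 0.00800 M/min, which at that pace clears the charge in 6.25 min. In the larch run the fall is 0.00270 M/min, which clears its charge in 9.26 min. So twice the charge of both reactants together gives a fall 2.96 times as fast, as far as these scattered readings tell.

The next rung is the end of the elm and larch runs. Between 15 min and 26 min the logarithm of c(starting material) falls at 0.0611 /min in the elm run and at 0.0783 /min in the larch run. The larch tail, at lower concentrations, reads faster than the elm tail, though these are readings with scatter. The two slopes stand within a factor 1.28 of each other although the charges differ by a factor 2.00, so we read the tail as first-order in c(starting material). We carry the tail time, the time in which late readings of c(starting material) fall by a factor e, taken from the mean of the two slopes: 14.3 min.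

The top rung is the oak flask itself. Partner is the limiting reagent there, and it can turn half of the starting material. The tail, however, is read as first-order in starting material, so in our own reckoning it is not held to the charge of partner. We let it run from the start of the oak flask over 26 min, which is longer than the tail time, and exp(−time/tail time) then gives 16.3 % of the charge.

The forecast gave 52 %, with a range of 50.2 % to 56 %, saying “the floor is 50% remaining”. The oak flask gives 14.7 %.

    2 free catalyst ⇌ catalyst dimer, settled at all times (9250 /M)
    free catalyst + starting material + partner → target + free catalyst (22140 /M²/min)
    2 partner → lost reagent (5.022 /M/min)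
    starting material → decomposed substrate (0.05400 /min)

That value of 14.7 % corresponds to a fall by a factor e in every 13.6 min on average in the oak flask, against the tail time of 14.3 min. In the birch run, the tail time takes the reading 0.0132 M at 15 min to 0.00612 M at 26 min, lower than the reading of 0.0075 M. In the oak flask, the target step and the partner's own loss, with a first half-life of 3.98 min by that step by itself, ran while partner was there. Decomposition of starting material ran throughout, on a time of 18.5 min, and by itself it leaves 24.6 % of the charge over 26 min.

The numbers in the tables come from a simulation with constants of no real substance; the scatter is artificial.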